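**Plan**

1. Numbering: ring B is C5 (O, isopropenyl)–C6–C7–C8 (CH3)–C9 (lactone carbonyl C20; chain C11–C12 to the butenolide C13–C16 with O–C15)–C10 (H; chain C1–C2–C3 ester).
2. Enabling feature: C20–C9–C10–C1 of ring B and its lactone repeat the α-alkylbutenolide C16–C13–C14–C15 of the side chain, so both halves come from one symmetric bis-butenolide built on the adipate chain C20–C9–C11–C12–C13–C16.
3. Cuts, in order: C1–C2 (ester chain); C5–isopropenyl and C5–O (back to a C5 ketone with the lactone on O–C1); C8–C9 and C5–C10 (Diels–Alder); both butenolide rings (aldol, lactonisation, elimination).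
4. Forward: dimethyl adipate → bis-butenolide → ring B by [4+2] addition of (E)-piperylene to one butenolide → C5 ketone → isopropenyl addition with transfer of the lactone from O–C1 to O–C5 → two-carbon extension at C1.
5. Stereochemistry: C8, C9 and C10 come from the endo, ortho cycloaddition under a chiral oxazaborolidinium catalyst; C5 comes from equatorial attack of the isopropenyl nucleophile anti to the axial C20, and only the resulting cis alkoxide can take over the acyl group.

Key step: step 4

Assumption: the sense of induction of the oxazaborolidinium catalyst with an α-alkylbutenolide is not established; the (S)-catalyst is written, and its mirror image would be used if the opposite face is attacked.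

**Step 1**
Reactants: 1 dimethyl adipate; 2 (tert-butyldimethylsilyloxy)acetaldehyde (two molecules are incorporated)
Product: 4 dimethyl 2,5-bis[2-(tert-butyldimethylsilyloxy)-1-hydroxyethyl]hexanedioate (diastereomer mixture), via dilithium bis-enolate 3 (not isolated)
Conditions: LiN(iPr)2 (2.3 equiv), THF, −78 °C, 1 added slowly; then 2 (2.4 equiv), −78 °C; AcOH quench at −78 °C
Reagents that add atoms: (tert-butyldimethylsilyloxy)acetaldehyde (second equivalent of 2), O=CCO[Si](C)(C)C(C)(C)C
Why: Twofold lithium-enolate aldol addition, in which bis-enolate 3 (formed by inverse addition at −78 °C, where Dieckmann condensation is slow) adds at each α-carbon to one molecule of the aldehyde, so that two molecules of 2 end up in 4; the four stereocentres formed as a mixture are all removed in step 3.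

**Step 2**
Reactants: 4 bis-aldol
Product: 6 3,3'-(ethane-1,2-diyl)bis(4-hydroxydihydrofuran-2(3H)-one) (diastereomer mixture), via tetrahydroxy diester 5 (not isolated)
Conditions: p-TsOH·H2O (10 mol %), MeOH, 23 °C
Reagents that add atoms: none
Why: Acid-catalysed methanolysis of the two primary silyl ethers gives 5, whose γ-hydroxy ester units close to the five-membered lactones (lactonisation), the secondary hydroxyls being placed only for a strained four-membered ring.

**Step 3**
Reactants: 6 bis(hydroxylactone)
Product: 8 3,3'-(ethane-1,2-diyl)bis(furan-2(5H)-one), via bis(methanesulfonate) 7 (not isolated)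
Conditions: MsCl (2.5 equiv), Et3N (6 equiv), CH2Cl2, 0 → 23 °C
Reagents that add atoms: none
Why: Mesylation and E1cB elimination of the β-mesyloxy lactones 7 through the lactone enolate, which needs no particular relative configuration, puts each alkene in conjugation with its carbonyl and erases every stereocentre.

**Step 4**
Reactants: 8 bis-butenolide; 9 (E)-penta-1,3-diene
Product: 10 (3aS,7R,7aR)-7-methyl-7a-[2-(2-oxo-2,5-dihydrofuran-3-yl)ethyl]-3a,4,7,7a-tetrahydro-2-benzofuran-1(3H)-one (C8 methyl, C9–C20 and C10–C1 all cis)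
Conditions: 8 (3 equiv), 9 (1 equiv), (S)-1-(2-methylphenyl)-3,3-diphenyltetrahydro-1H,3H-pyrrolo[1,2-c][1,3,2]oxazaborole (20 mol %) activated with AlBr3 (16 mol %), CH2Cl2, −40 → −20 °C; unreacted 8 recovered
Reagents that add atoms: none
Why: Proposed new method: the cationic oxazaborolidinium formed from the oxazaborolidine and AlBr3 should bind one lactone carbonyl of 8 and lower the LUMO of its C9=C10 bond, so that the diene adds in a concerted, asynchronous [4+2] cycloaddition of normal electron demand; the closest known reaction types are the enantioselective Diels–Alder additions of acyclic dienes to enones, acrylates and quinones with this class of catalyst and the achiral Lewis-acid or high-pressure additions of piperylene to 2-alkylcycloalkenones and butenolides. Ring B closes in this one intermolecular cycloaddition (C8–C9 and C5–C10 formed suprafacially on both partners), necessarily cis-fused to the C20–O–C1 lactone. The unsubstituted terminus C5 has the larger HOMO coefficient and bonds to the β-carbon C10, which puts the methyl-bearing C8 next to the quaternary C9 (ortho product). C9 and C10 keep the cis geometry of the ring alkene, C8 is set by the E geometry of the diene with the Lewis-acid-bound carbonyl endo (methyl cis to C20), and the absolute configuration of all three depends only on which face of the bound butenolide the catalyst leaves open. Mono-addition is secured by the threefold excess of 8, whose two alkenes are equivalent, so that addition to either gives 10 and the untouched half is already the side chain of the target.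

**Step 5**
Reactants: 10 cycloadduct
Product: 11 (3aS,7R,7aR)-7-methyl-7a-[2-(2-oxo-2,5-dihydrofuran-3-yl)ethyl]-3a,7a-dihydro-2-benzofuran-1,4(3H,7H)-dione (C5 ketone conjugated with C6=C7)
Conditions: Rh2(C6H10NO)4 [dirhodium tetrakis(caprolactamate)] (1 mol %), 70% aq t-BuOOH (5 equiv), ClCH2CH2Cl, 40 °C
Reagents that add atoms: tert-butyl hydroperoxide, CC(C)(C)OO
Why: Rhodium-catalysed allylic oxidation with tert-butyl hydroperoxide (radical chain through the tert-butylperoxyl radical) should take hydrogen from the unhindered C5 methylene of the electron-rich ring alkene, not from C8–H (shielded by the quaternary C9 and its own methyl) or from the allylic positions of the electron-poor butenolide, and only C5 can give the conjugated ketone without allylic transposition.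

**Step 6**
Reactants: 11 enone
Product: 12 (3aS,7R,7aR)-7-methyl-7a-[2-(2-oxo-2,5-dihydrofuran-3-yl)ethyl]hexahydro-2-benzofuran-1,4-dione (C5 ketone, ring B saturated)
Conditions: [(Ph3P)CuH]6 (0.2 equiv), H2O (3 equiv), benzene, 23 °C
Reagents that add atoms: none
Why: Copper hydride conjugate reduction delivers hydride to C7 of the ketone-activated alkene much faster than to the ester-activated butenolide, and water then protonates C6, so C8 and C10 are untouched.

**Step 7**
Reactants: 12 ketone; 13 isopropenylmagnesium bromide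
Product: 16 (1R,2R,5S,8S)-2-methyl-1-[2-(2-oxo-2,5-dihydrofuran-3-yl)ethyl]-5-(prop-1-en-2-yl)-8-[(triethylsilyloxy)methyl]-6-oxabicyclo[3.2.1]octan-7-one, via bromomagnesium tertiary alkoxide 14 (not isolated), via bromomagnesium primary alkoxide 15 (not isolated)
Conditions: 13 (1.2 equiv), LaCl3·2LiCl (1.0 equiv), THF, −78 → 0 °C; then Et3SiCl (2 equiv), 4-(dimethylamino)pyridine (10 mol %), 0 °C
Reagents that add atoms: chlorotriethylsilane, CC[Si](Cl)(CC)CC
Why: Lanthanide-promoted Grignard 1,2-addition to the ketone (lactones untouched at low temperature) from the equatorial direction, away from the axial C20, sets C5 with its oxygen cis to C20 in 14; this 1,3-diaxial alkoxide takes over the acyl group through a five-membered transition state (translactonisation) to give 15, and only the primary alkoxide of 15 is silylated, which drains the equilibrium.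

**Step 8**
Reactants: 16 triethylsilyl ether
Product: 18 (1R,2R,5S,8R)-2-methyl-7-oxo-1-[2-(2-oxo-2,5-dihydrofuran-3-yl)ethyl]-5-(prop-1-en-2-yl)-6-oxabicyclo[3.2.1]octane-8-carbaldehyde, via alkoxysulfonium chloride 17 (not isolated)
Conditions: (COCl)2, DMSO, CH2Cl2, −78 → −40 °C; then iPr2NEt, −78 → −20 °C
Reagents that add atoms: none
Why: Swern oxidation applied directly to a primary triethylsilyl ether, in which the chlorosulfonium salt cleaves the Si–O bond to give 17 and the hindered amine collapses it to the aldehyde at low temperature, so the free γ-hydroxy lactone that could close back onto C20 is never formed.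

**Step 9**
Reactants: 18 aldehyde; 19 2,2-dimethyl-1,3-dioxane-4,6-dione
Product: 21 5-{[(1R,2R,5S,8R)-2-methyl-7-oxo-1-[2-(2-oxo-2,5-dihydrofuran-3-yl)ethyl]-5-(prop-1-en-2-yl)-6-oxabicyclo[3.2.1]octan-8-yl]methyl}-2,2-dimethyl-1,3-dioxane-4,6-dione, via alkylidene dioxanedione 20 (not isolated)
Conditions: 19 (1.1 equiv), diethyl 2,6-dimethyl-1,4-dihydropyridine-3,5-dicarboxylate (1.1 equiv), L-proline (10 mol %), EtOH, 23 °C
Reagents that add atoms: none
Why: Three-component reductive alkylation (Knoevenagel condensation, then transfer hydrogenation), in which the doubly activated alkene of 20 is reduced by the dihydropyridine as it forms, whereas the butenolide, the isopropenyl group and the lactones are not electrophilic enough to accept its hydride.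

**Step 10**
Reactants: 21 alkyl dioxanedione
Product: 23 methyl 3-[(1R,2R,5S,8R)-2-methyl-7-oxo-1-[2-(2-oxo-2,5-dihydrofuran-3-yl)ethyl]-5-(prop-1-en-2-yl)-6-oxabicyclo[3.2.1]octan-8-yl]propanoate (target), via malonic half ester 22 (not isolated)
Conditions: MeOH/pyridine 1:4, 90 °C (sealed tube)
Reagents that add atoms: methanol, CO
Why: Methanolysis of the dioxanedione with loss of acetone gives half ester 22, which decarboxylates on heating to the methyl ester, while pyridine is too weak a base to open the hindered tertiary lactone or to epimerise any centre.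

**Compound list**

1 | dimethyl adipate | COC(=O)CCCCC(=O)OC | starting material
2 | (tert-butyldimethylsilyloxy)acetaldehyde | O=CCO[Si](C)(C)C(C)(C)C | starting material
3 | dilithium bis-enolate of dimethyl adipate | COC(O[Li])=CCCC=C(OC)O[Li] | intermediate (not isolated)
4 | dimethyl 2,5-bis[2-(tert-butyldimethylsilyloxy)-1-hydroxyethyl]hexanedioate (diastereomer mixture) | COC(=O)C(CCC(C(=O)OC)C(O)CO[Si](C)(C)C(C)(C)C)C(O)CO[Si](C)(C)C(C)(C)C | intermediate
5 | dimethyl 2,5-bis(1,2-dihydroxyethyl)hexanedioate (diastereomer mixture) | COC(=O)C(CCC(C(=O)OC)C(O)CO)C(O)CO | intermediate (not isolated)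
6 | 3,3'-(ethane-1,2-diyl)bis(4-hydroxydihydrofuran-2(3H)-one) (diastereomer mixture) | O=C1OCC(O)C1CCC1C(O)COC1=O | intermediate
7 | bis(methanesulfonate) of 6 | CS(=O)(=O)OC1COC(=O)C1CCC1C(OS(C)(=O)=O)COC1=O | intermediate (not isolated)
8 | 3,3'-(ethane-1,2-diyl)bis(furan-2(5H)-one) | O=C1OCC=C1CCC1=CCOC1=O | intermediate
9 | (E)-penta-1,3-diene | C=C/C=C/C | starting material
10 | (3aS,7R,7aR)-7-methyl-7a-[2-(2-oxo-2,5-dihydrofuran-3-yl)ethyl]-3a,4,7,7a-tetrahydro-2-benzofuran-1(3H)-one | C1C=C[C@@H](C)[C@@]2(CCC3=CCOC3=O)C(=O)OC[C@@H]12 | intermediate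
11 | (3aS,7R,7aR)-7-methyl-7a-[2-(2-oxo-2,5-dihydrofuran-3-yl)ethyl]-3a,7a-dihydro-2-benzofuran-1,4(3H,7H)-dione | O=C1C=C[C@@H](C)[C@@]2(CCC3=CCOC3=O)C(=O)OC[C@@H]12 | intermediate
12 | (3aS,7R,7aR)-7-methyl-7a-[2-(2-oxo-2,5-dihydrofuran-3-yl)ethyl]hexahydro-2-benzofuran-1,4-dione | O=C1CC[C@@H](C)[C@@]2(CCC3=CCOC3=O)C(=O)OC[C@@H]12 | intermediate
13 | isopropenylmagnesium bromide | C=C(C)[Mg]Br | starting material
14 | bromomagnesium alkoxide of (3aS,4S,7R,7aR)-4-hydroxy-7-methyl-7a-[2-(2-oxo-2,5-dihydrofuran-3-yl)ethyl]-4-(prop-1-en-2-yl)hexahydro-2-benzofuran-1(3H)-one (C5–O cis to C20) | C=C(C)[C@]1(O[Mg]Br)CC[C@@H](C)[C@@]2(CCC3=CCOC3=O)C(=O)OC[C@@H]12 | intermediate (not isolated)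
15 | bromomagnesium alkoxide of the 8-(hydroxymethyl) bridged lactone (lactone now on O–C5) | C=C(C)[C@@]12CC[C@@H](C)[C@@](CCC3=CCOC3=O)(C(=O)O1)[C@H]2CO[Mg]Br | intermediate (not isolated)
16 | (1R,2R,5S,8S)-2-methyl-1-[2-(2-oxo-2,5-dihydrofuran-3-yl)ethyl]-5-(prop-1-en-2-yl)-8-[(triethylsilyloxy)methyl]-6-oxabicyclo[3.2.1]octan-7-one | C=C(C)[C@@]12CC[C@@H](C)[C@@](CCC3=CCOC3=O)(C(=O)O1)[C@H]2CO[Si](CC)(CC)CC | intermediate
17 | dimethyl(alkoxy)sulfonium chloride of the C1 oxygen | C=C(C)[C@@]12CC[C@@H](C)[C@@](CCC3=CCOC3=O)(C(=O)O1)[C@H]2CO[S+](C)C.[Cl-] | intermediate (not isolated)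
18 | (1R,2R,5S,8R)-2-methyl-7-oxo-1-[2-(2-oxo-2,5-dihydrofuran-3-yl)ethyl]-5-(prop-1-en-2-yl)-6-oxabicyclo[3.2.1]octane-8-carbaldehyde | C=C(C)[C@@]12CC[C@@H](C)[C@@](CCC3=CCOC3=O)(C(=O)O1)[C@H]2C=O | intermediate
19 | 2,2-dimethyl-1,3-dioxane-4,6-dione | CC1(C)OC(=O)CC(=O)O1 | starting material
20 | 5-alkylidene-2,2-dimethyl-1,3-dioxane-4,6-dione from 18 (C1=C bond to the dioxanedione) | C=C(C)[C@@]12CC[C@@H](C)[C@@](CCC3=CCOC3=O)(C(=O)O1)[C@H]2C=C4C(=O)OC(C)(C)OC4=O | intermediate (not isolated)
21 | 5-{[(1R,2R,5S,8R)-2-methyl-7-oxo-1-[2-(2-oxo-2,5-dihydrofuran-3-yl)ethyl]-5-(prop-1-en-2-yl)-6-oxabicyclo[3.2.1]octan-8-yl]methyl}-2,2-dimethyl-1,3-dioxane-4,6-dione | C=C(C)[C@@]12CC[C@@H](C)[C@@](CCC3=CCOC3=O)(C(=O)O1)[C@H]2CC4C(=O)OC(C)(C)OC4=O | intermediate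
22 | 2-(methoxycarbonyl)-3-[(1R,2R,5S,8R)-bicyclic lactone-8-yl]propanoic acid (malonic half ester) | C=C(C)[C@@]12CC[C@@H](C)[C@@](CCC3=CCOC3=O)(C(=O)O1)[C@H]2CC(C(=O)O)C(=O)OC | intermediate (not isolated)
23 | methyl 3-[(1R,2R,5S,8R)-2-methyl-7-oxo-1-[2-(2-oxo-2,5-dihydrofuran-3-yl)ethyl]-5-(prop-1-en-2-yl)-6-oxabicyclo[3.2.1]octan-8-yl]propanoate | C=C(C)[C@@]12CC[C@@H](C)[C@@](CCC3=CCOC3=O)(C(=O)O1)[C@H]2CCC(=O)OC | target

**Step count**

Total steps: 10. Longest linear sequence: 10 steps (1 → 23).

**Steps most likely to fail**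

Step 4 (proposed new method). The α-alkyl group removes the α-C–H contact that normally organises this catalyst class on the dienophile, so binding may be weak, turnover slow and face selection poor, and a second cycloaddition on the remaining butenolide may compete. The fallback uses known chemistry and sets out from 8 and 9: the two are combined with EtAlCl2 in CH2Cl2 at 0 °C, or without catalyst at 12 kbar. This should give the same endo, ortho adduct as the racemate, that is 10 together with its mirror image, the (3aR,7S,7aS)-adduct ent-10 F1. The two are separated by preparative chromatography on an amylose tris(3,5-dimethylphenylcarbamate) stationary phase, and the route is rejoined at 10.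

Step 5. Hydrogen abstraction may occur at the tertiary C8–H or on the butenolide side, oxygen may be delivered to the transposed allylic terminus, and the enone may be over-oxidised at its γ-position C8. The fallback sets out from 8, returns at 12, and brings the C5 oxygen in as a silyl group on the diene terminus. (1E,3E)-1-(Dimethylphenylsilyl)penta-1,3-diene F2 is made from (E)-pent-3-en-1-yne and PhMe2SiH with Pt2[(CH2=CHMe2Si)2O]3 (zerovalent platinum) and is used in place of 9 under the step 4 conditions. The methyl group should still govern regiochemistry and both outside groups should end cis to C20, giving the allylsilane adduct F3. Hydrogenation (H2, RhCl(PPh3)3, benzene) should reduce only the disubstituted ring alkene to the saturated silane F4. Fleming–Tamao oxidation (HBF4·OEt2, CH2Cl2; then 3-chloroperbenzoic acid, KF, DMF) replaces silicon by oxygen with retention to give the C5 alcohol F5, which is oxidised at once (Dess–Martin oxidation, NaHCO3, CH2Cl2) to ketone 12.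

Step 9. C10–H lies anti to the C5–O bond, so the C5 carboxylate may be lost by β-elimination through the enamine of 18 or through γ-deprotonated 20, and condensation at the hindered aldehyde may be slow. The fallback avoids base, sets out from 18 and returns at 23. Mukaiyama aldol addition of 1-methoxy-1-(trimethylsilyloxy)ethene (BF3·OEt2, CH2Cl2, −78 °C) gives the β-hydroxy ester F6 as a C1 epimer mixture. O-Phenyl chlorothionoformate with pyridine converts it to the phenyl thionocarbonate F7. Barton–McCombie deoxygenation (Bu3SnH, azobisisobutyronitrile, toluene, 80 °C, high stannane concentration) then removes the C1 oxygen and gives 23.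

**Further compounds**

F1 | step 4 | (3aR,7S,7aS)-7-methyl-7a-[2-(2-oxo-2,5-dihydrofuran-3-yl)ethyl]-3a,4,7,7a-tetrahydro-2-benzofuran-1(3H)-one (enantiomer of 10, formed with it as the racemate) | C1C=C[C@H](C)[C@]2(CCC3=CCOC3=O)C(=O)OC[C@H]12
F2 | step 5 | (1E,3E)-1-(dimethylphenylsilyl)penta-1,3-diene | C/C=C/C=C/[Si](C)(C)c1ccccc1
F3 | step 5 | allylsilane adduct: 10 carrying a dimethylphenylsilyl group at C5, cis to C1 and C20 | C[Si](C)(c1ccccc1)[C@H]1C=C[C@@H](C)[C@@]2(CCC3=CCOC3=O)C(=O)OC[C@@H]12
F4 | step 5 | saturated silane: F3 with C6–C7 reduced | C[Si](C)(c1ccccc1)[C@H]1CC[C@@H](C)[C@@]2(CCC3=CCOC3=O)C(=O)OC[C@@H]12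
F5 | step 5 | C5 alcohol: F4 with hydroxyl in place of silicon, same configuration | O[C@H]1CC[C@@H](C)[C@@]2(CCC3=CCOC3=O)C(=O)OC[C@@H]12
F6 | step 9 | methyl 3-hydroxy-3-[(1R,2R,5S)-bicyclic lactone-8-yl]propanoate (C1 epimers) | C=C(C)[C@@]12CC[C@@H](C)[C@@](CCC3=CCOC3=O)(C(=O)O1)[C@H]2C(O)CC(=O)OC
F7 | step 9 | O-phenyl thionocarbonate of F6 | C=C(C)[C@@]12CC[C@@H](C)[C@@](CCC3=CCOC3=O)(C(=O)O1)[C@H]2C(CC(=O)OC)OC(=S)Oc4ccccc4
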